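The earlier runs and the new flask were computed from invented constants; noise was put on by code.

The pitfall in these runs is to treat the quenched share as a fixed fraction of the free monomer, when the protic impurity that does the quenching falls as it reacts.

| flask | free monomer | protic impurity | initiator | temperature | remark | time |
|---|---|---|---|---|---|---|
| gamma | 0.50 M | 0.50 M | 2.2 mM | 15 °C | run made earlier |  |
| epsilon | 0.75 M | 0.50 M | 2.2 mM | 40 °C | run made earlier |  |
| blue | 1.0 M | 0.500 M | 2.2 mM | 20 °C |  | 8.0 d |
| teal | 1.0 M | 0.500 M | 2.2 mM | 60 °C |  | 8.0 d |
| ochre | 1.0 M | 0.500 M | 2.2 mM | 40 °C |  | 8.0 d |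

- gamma (time / d: monomer in chains / %, free monomer / %): 1.25: 70.1, 15.2; 2.50: 81.9, 1.5; 4.00: 81.7, 0; 5.00: 82.4, 0; 6.00: 82.0, 0
- epsilon (time / h: monomer in chains / %, free monomer / %): 12.0: 76.0, 0.2; 20.0: 76.6, 0; 40.0: 77.7, 0.4; 48.0: 76.9, 0.1

(readings scatter by 0.5 percentage points)

- the flask with the highest amount of monomer in chains, in percent of the free monomer charged ("all alike" if they lie within 1.5 percentage points) (blue / teal / ochre / all alike)
- final monomer in chains, as a percentage of the free monomer charged, in blue
- final monomer in chains, as a percentage of the free monomer charged, in teal
- final monomer in chains, as a percentage of the free monomer charged, in ochre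

Free monomer goes two ways, into chains at the living ends and into quenched substrate with the protic impurity, each rate in proportion to free monomer. So free monomer cancels from the split, and I reckon in logarithms: monomer in chains = reach × ln(impurity charged / impurity left).

In gamma, free monomer reads 0% at 4.00 d, so I take the last reading as the final split. Its 82.0% in chains leaves 0.0900 M quenched, and the reach, the molar amount of monomer in chains made per natural-log unit of fall in impurity, is 2.07 M. Epsilon's last reading gives 1.36 M at 40 °C.

In powers of ten, the reach loses a decade per 137 K. A straight line in its logarithm gives 1.90 M for blue and 0.968 M for teal, while ochre takes epsilon's value at the same temperature. I assume the free monomer is used up and put each reach into the balance by repeated substitution. That gives 82.4% in blue, 78.1% in ochre and 73.4% in teal, so blue leads.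

The weak link is a reach held constant through a run, so I test it on gamma's first reading, taken while free monomer still stands. There the reach comes to 2.20 M. Its quenched share of 14.7% is a difference of two readings, each with a scatter of 0.5 percentage points, so this reading does not separate the two reaches, and a constant reach stays my assumption, neither shown nor refuted.

The forecast names blue, with 82.3% there, 74% in teal and 78.2% in ochre, on the ground that “the quench gains with temperature”, and my teal figure stands a little lower than its own.

The flasks give 84.5% in blue, 78.8% in ochre and 73.2% in teal, so blue is highest.

    free monomer + initiator → living end + monomer in chains (k = 2.30 M⁻¹ h⁻¹, Ea = 63.0 kJ mol⁻¹)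
    free monomer + living end → monomer in chains + living end, rate k2*[living end]*[free monomer] (k = 280 M⁻¹ h⁻¹, Ea = 61.0 kJ mol⁻¹)
    living end + monomer in chains → dead end (k = 0.0540 M⁻¹ h⁻¹, Ea = 80.0 kJ mol⁻¹)
    protic impurity + free monomer → quenched substrate (k = 0.310 M⁻¹ h⁻¹, Ea = 78.0 kJ mol⁻¹)
    (constants at 40 °C)

Read back, teal's reach is 0.953 M against my 0.968 M, but blue's is 2.27 M, above gamma's 2.07 M. Teal's neighbour, charged with 0.0013 M of initiator, gives 66.6%, a reach of 0.605 M, where my teal reach scaled by initiator gives 0.572 M. Blue has come to rest, with free monomer at 0% at 8.00 d. By 80.0 d its dead end climbs from 0.138% to 0.216%, and its monomer in chains moves by at most 0.078 points.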